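**The crossing.** 0.522 M of first nucleophile was the number I drew from the earlier runs. It is the crossing concentration C*, at which first nucleophile takes what the substrate becomes as fast as an unseen first-order loss does. I supposed that the share of substrate ending as target is f = B/(B + C*), with B the mean first nucleophile over a run.

| flask | substrate | first nucleophile | solid second nucleophile | remark | time |
|---|---|---|---|---|---|
| Wednesday's | 0.15 M | 1.1 equiv | 0.50 equiv | run made earlier |  |
| Monday's | 0.60 M | 1.1 equiv | 0.50 equiv | run made earlier |  |
| flask | 0.30 M | 1.10 equiv | 0.500 equiv |  | 5.0 d |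

| run | time / d | other capture product / % | target / % |
|---|---|---|---|
| Wednesday's | 0.250 | 0.5 | 7.6 |
| Wednesday's | 0.333 | 0.9 | 7.2 |
| Wednesday's | 0.500 | 0.8 | 12.5 |
| Wednesday's | 0.833 | 2.8 | 17.9 |
| Wednesday's | 1.25 | 2.3 | 20.8 |
| Wednesday's | 2.08 | 3.8 | 20.6 |
| Wednesday's | 3.00 | 1.5 | 24.3 |
| Monday's | 0.167 | 0 | 10.8 |
| Monday's | 0.500 | 0 | 25.8 |
| Monday's | 0.833 | 0.8 | 36.3 |
| Monday's | 1.25 | 0.9 | 41.4 |
| Monday's | 1.67 | 2.6 | 46.9 |
| Monday's | 2.50 | 2.8 | 49.1 |
| Monday's | 3.00 | 1.6 | 49.5 |

(readings scatter by 1 percentage point)

- at the start none of the solid second nucleophile is in solution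

1. ratio of other capture product to target at 1.5 h
2. ratio of other capture product to target at 5.0 d

**Two ways.** The last target reading was 24.3% in Wednesday's run and 49.5% in Monday's run. Taking B as the charge less half the target, Wednesday's run gave C* = 0.457 M and Monday's run gave 0.522 M, so they parted by 0.0650 M. Wednesday's last two target readings differ by 3.7 percentage points, more than the 0.4 points of Monday's, so I kept Monday's value.

**My reckoning.** In the new flask, the charged 0.330 M of first nucleophile gave f = 38.7%. Taking B as the charge less half of that share gave a mean of 0.272 M, hence f = 34.3%, and a further round of the reckoning gave 34.8%. Late readings of the other capture product averaged 2.43% across both runs, so I expected a late ratio of 0.0698. I had no reckoning of my own for the early ratio.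

**The forecast.** It gave 0.035 early and 0.07 late, holding that “Dissolved second nucleophile is evidently lost to something unseen in dilute solution”.

**The result.** The flask gave 0.00887 at 1.5 h and 0.0946 at 5.0 d.

    first nucleophile + intermediate → target (k = 2.90 M⁻¹ h⁻¹)
    intermediate → solvolysis product (k = 1.30 h⁻¹)
    substrate → intermediate (k = 0.0580 h⁻¹)
    second nucleophile + intermediate → other capture product (k = 1.00 M⁻¹ h⁻¹)
    solid second nucleophile ⇌ second nucleophile, rate k5*(cs5 - [second nucleophile]) while solid is left; crystals form when [second nucleophile] > cs5 (solubility = 0.130 M, k = 0.0760 h⁻¹)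
    intermediate → decomposed reagent (k = 0.0410 h⁻¹)

**Put to use.** At 5.00 d the flask held 3.39% of other capture product, more than the 2.43% I had averaged from the late readings of the earlier runs, on 35.8% of target. In the neighbouring flask with 2.80 equiv of first nucleophile, C* gives f = 58.9%, and that flask held 60.4% of target at 5.00 d.

(The readings come from a simulation with constants of no real substance; noise was put on by code.)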